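**Plan**

1. Retrosynthesis: the C2 ester and the C8–C17 bond (enol triflate methylation) are cut first. Ring B is opened at C6=C7 (aldol condensation of a C8 methyl ketone with a C6 aldehyde). Ring A is then cut at C3–C4 and C5–C10 in one [4+2] event. C1–C2 (Stille coupling) and C9–C10 (epoxide opening) lead back to (S)-linalool.
2. Enabling feature: ring A carries its only oxygen at C2, between the C1 and C3 methylenes and 1,4 to C5, and C5 carries C6. This is the retron of a 2-alkoxydiene C3=C2–C1=C10 adding to a C4=C5 alkene that is activated through C6 at the aldehyde level.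
3. Forward: linalool supplies C7–C9 and C11–C16. Its (E)-methyl group is oxidised, and the glycol made from it carries 3-methylbut-2-enal as a dioxolane. This temporary ring is tether, activator (alkenyl oxocarbenium ion) and, after glycol cleavage, the C8 methyl ketone.
4. Ring order: ring A together with a temporary oxane (key step), then carbocyclic ring B by aldol condensation, then C17, the C2 carbinol, the ester and desilylation.
5. Stereochemistry: C13 comes from (S)-linalool; C8 and C9 from Sharpless epoxidation and SN2 opening; C10 and C5 from the chair of the cycloaddition (C5 and C9 are also under thermodynamic control once the C6 and C8 carbonyl groups exist); C2 from equilibration to the equatorial carbinol.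

Key step: step 9

Remark on the chemistry: labdane numbering (C1–C20) is used for every intermediate, and (S)-(+)-linalool of high enantiomeric purity is assumed to be commercially available.

**Route**

Step 1
Reactants: 1 (S)-(+)-linalool
Product: 2 (S)-linalool tert-butyldimethylsilyl ether
Conditions: t-BuMe2SiOTf, 2,6-lutidine, CH2Cl2, 0 °C to rt
Reagents that add atoms: tert-butyldimethylsilyl trifluoromethanesulfonate, CC(C)(C)[Si](C)(C)OS(=O)(=O)C(F)(F)F
Why: Silylation of a tertiary alcohol with a silyl triflate and a hindered base is routine, and the ether keeps the C13 oxygen from attacking the later C8–C9 epoxide and from ionising under Lewis acids; C13 is untouched.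

Step 2
Reactants: 2 (S)-linalool tert-butyldimethylsilyl ether
Product: 3 (2E,6S)-6-(tert-butyldimethylsilyloxy)-2,6-dimethylocta-2,7-dien-1-ol
Conditions: SeO2 (cat.), t-BuOOH, salicylic acid (cat.), CH2Cl2, rt
Reagents that add atoms: tert-butyl hydroperoxide, CC(C)(C)OO
Why: Selenium dioxide allylic oxidation (ene reaction, then [2,3]-sigmatropic shift) should hydroxylate only the (E)-methyl group of the trisubstituted alkene, since the vinyl group has no allylic hydrogen.

Step 3
Reactants: 3 (2E,6S)-6-(tert-butyldimethylsilyloxy)-2,6-dimethylocta-2,7-dien-1-ol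
Product: 4 [(2S,3S)-3-[(3S)-3-(tert-butyldimethylsilyloxy)-3-methylpent-4-en-1-yl]-2-methyloxiran-2-yl]methanol
Conditions: Ti(OiPr)4 (cat.), L-(+)-diethyl tartrate (cat.), t-BuOOH, 4 Å molecular sieves, CH2Cl2, −20 °C
Reagents that add atoms: tert-butyl hydroperoxide, CC(C)(C)OO
Why: Sharpless asymmetric epoxidation of an (E)-2-methyl allylic alcohol is reagent-controlled, and L-(+)-tartrate should give the (2S,3S)-epoxide, which sets C9 and the temporary C8 centre; the vinyl group has no free allylic hydroxyl and stays inert.

Step 4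
Reactants: 4 the (2S,3S)-epoxy alcohol; 5 ethynyltrimethylsilane
Product: 6 (2R,3S)-3-[(3S)-3-(tert-butyldimethylsilyloxy)-3-methylpent-4-en-1-yl]-2-methyl-5-(trimethylsilyl)pent-4-yne-1,2-diol
Conditions: 5, n-BuLi, then Et2AlCl, toluene, 0 °C (gives Et2Al–C≡C–SiMe3); then 4, 0 °C to rt; aq. potassium sodium tartrate
Reagents that add atoms: none
Why: Hydroxyl-directed opening of a 2,3-epoxy alcohol by an alkynylalane is an SN2 reaction at C-3 (here C9) with inversion, away from the fully substituted C8, so C9 receives C10 with defined configuration and the C8 glycol is set free.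

Step 5
Reactants: 6 the silylalkyne diol
Product: 7 (2R,3S)-3-[(3S)-3-(tert-butyldimethylsilyloxy)-3-methylpent-4-en-1-yl]-2-methylpent-4-yne-1,2-diol
Conditions: K2CO3, MeOH, rt
Reagents that add atoms: none
Why: Base-mediated protodesilylation of the alkynylsilane frees the terminal alkyne without touching the silyl ether or the stereocentres.

Step 6
Reactants: 7 the terminal alkyne diol
Product: 9 (2R,3S,4E)-3-[(3S)-3-(tert-butyldimethylsilyloxy)-3-methylpent-4-en-1-yl]-5-iodo-2,4-dimethylpent-4-ene-1,2-diol, via alkenyldimethylalane 8 (not isolated)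
Conditions: Me3Al, Cp2ZrCl2, CH2Cl2, 0 °C to rt; then I2, THF, −30 to 0 °C
Reagents that add atoms: trimethylaluminium, C[Al](C)C; iodine, II
Why: Negishi zirconium-catalysed carboalumination adds CH3 and aluminium syn across the terminal alkyne with the methyl on the internal carbon (C10), and iodinolysis with retention should give the (E)-iodoalkene in which the C10 methyl is cis to the future C2; the glycol is carried as its aluminium alkoxide.

Step 7
Reactants: 9 the iodoalkene diol; 10 1,1-diethoxy-3-methylbut-2-ene
Product: 11 (4R)-4-[(1E,3S,6S)-6-(tert-butyldimethylsilyloxy)-1-iodo-2,6-dimethylocta-1,7-dien-3-yl]-4-methyl-2-(2-methylprop-1-en-1-yl)-1,3-dioxolane (both epimers at the acetal carbon)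
Conditions: pyridinium p-toluenesulfonate (cat.), CH2Cl2, 4 Å molecular sieves, rt
Reagents that add atoms: none
Why: Acid-catalysed transacetalisation of the 1,2-diol with the diethyl acetal should give the five-membered dioxolane, whose two acetal epimers converge on ionisation, and this places the future dienophile on the C8 oxygen.

Step 8
Reactants: 11 the iodoalkene dioxolane; 12 tributyl(1-ethoxyethenyl)stannane
Product: 13 (4R)-4-[(3E,5S,8S)-8-(tert-butyldimethylsilyloxy)-2-ethoxy-4,8-dimethyldeca-1,3,9-trien-5-yl]-4-methyl-2-(2-methylprop-1-en-1-yl)-1,3-dioxolane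
Conditions: Pd2(dba)3 (cat.), AsPh3, CuI (cat.), N-methylpyrrolidone, 40 °C
Reagents that add atoms: none
Why: Stille coupling of an alkenyl iodide with an α-alkoxyvinylstannane keeps the alkene geometry and runs under neutral conditions that both acid-labile groups tolerate, giving the 2-ethoxydiene with C9 trans to C2.

Step 9
Reactants: 13 the ethoxydiene dioxolane
Product: 14 tricyclic acetal: ring A [C1H=C2(OEt)–C3H2–C4Me2–C5H–C10Me] fused at C5–C10 to an oxane [C5–C6H–O–C8(Me)–C9H–C10] whose C6 and C8 are also bridged by O–CH2 (a 6,8-dioxabicyclo[3.2.1]octane); H-5 trans and the C9 side chain cis to the C10 methyl; the O–CH2 bridge on the face of the C10 methyl; 13S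
Conditions: Me3SiOTf (0.2 equiv), 2,6-di-tert-butyl-4-methylpyridine (0.3 equiv), CH2Cl2 (0.01 M), −78 to −40 °C; then Et3N
Reagents that add atoms: none
Why: Proposed new method: Me3SiOTf should open the dioxolane at its less hindered oxygen to an alkenyl oxocarbenium ion tethered through the C8 oxygen; the nucleophilic C3 terminus of the 2-ethoxydiene bonds to the tertiary cationic terminus C4 and the enol ether carbon C5 so formed adds to C10, so that C3–C4 and C5–C10 arise in one polar, asynchronous [4+2] event, after which the silylated CH2O arm recaptures the cyclic oxocarbenium ion at C6 and returns the catalyst. The closest known reaction type is the acid-catalysed ionic Diels–Alder reaction of 2-alkenyl-1,3-dioxolanes with 1,3-dienes, made intramolecular here through the acetal oxygen as a type 1 cycloaddition with the four-atom tether C9–C8–O–C6. Ring A closes as a cyclohexene (6-endo at C10 for the second bond) and the temporary oxane C5–C6–O–C8–C9–C10 closes at the same bond (6-exo at C10), the five-membered dioxolane then re-forming by oxygen attack on C6. C10 should be set by the chair of the forming oxane, in which the C9 side chain and the C8 methyl are both equatorial (a consequence of the anti epoxide opening in step 4), diene and dienophile are equatorial and the smaller C10 methyl is axial; the same chair puts H-5 trans to the C10 methyl, and C6 is an acetal carbon fixed by the bridge. The step needs conjugate rather than direct attack on the oxocarbenium ion and one diene face: the tether turns direct attack at C6 into an eight-membered closure, and the C8 and C9 centres from step 3 choose the face. The cationic dienophile and the electron-rich dienol ether should overcome the hindrance at the two quaternary termini C4 and C10, which the neutral partners would not do thermally.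

Step 10
Reactants: 14 the tricyclic acetal
Product: 16 13-(tert-butyldimethylsilyloxy)-17-norlabda-6,14-diene-2,8-dione (trans ring fusion; C5, C9, C10 and C13 configured as in the target), via keto aldehyde 15 (not isolated)
Conditions: H5IO6, THF/H2O, 0 °C to rt; extractive work-up; then NaOMe, MeOH, rt
Reagents that add atoms: water, O
Why: H5IO6 is both acid and glycol-cleaving oxidant, so enol ether and acetal hydrolysis (C2 ketone, C6 aldehyde) and cleavage of the C8 glycol (C8 methyl ketone, formaldehyde) should occur in one operation, and methoxide then drives the only irreversible pathway, the six-membered intramolecular aldol condensation of the methyl ketone carbon C7 onto the C6 aldehyde, while C5 (trans ring fusion) and C9 (equatorial side chain, cis to the C10 methyl) settle at their thermodynamic configurations by enolisation.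

Step 11
Reactants: 16 the enedione
Product: 18 13-(tert-butyldimethylsilyloxy)-2-hydroxy-17-norlabda-7,14-dien-8-yl trifluoromethanesulfonate (axial 2-hydroxyl, cis to the C10 methyl), via dilithium enolate alkoxide 17 (not isolated)
Conditions: LiBH(s-Bu)3 (2.3 equiv), THF, −78 °C; then PhNTf2, −78 to 0 °C
Reagents that add atoms: N-phenylbis(trifluoromethanesulfonimide), O=S(=O)(N(c1ccccc1)S(=O)(=O)C(F)(F)F)C(F)(F)F
Why: Conjugate reduction with enolate triflation: the bulky borohydride should add hydride 1,4 to the β-unsubstituted enone to give the C7=C8 enolate regiospecifically, which PhNTf2 traps on oxygen, while the C2 ketone is reduced from the equatorial side (the axial side is blocked by the syn-axial C4 and C10 methyls) to a hindered axial alkoxide that is not triflated and whose configuration is corrected in step 13.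

Step 12
Reactants: 18 the hydroxy enol triflate
Product: 19 (2S,5R,9R,10R,13S)-13-(tert-butyldimethylsilyloxy)labda-7,14-dien-2-ol (axial 2-hydroxyl)
Conditions: MeMgBr, Fe(acac)3 (cat.), THF/N-methylpyrrolidone, −20 °C
Reagents that add atoms: methylmagnesium bromide, C[Mg]Br
Why: Iron-catalysed cross-coupling of an enol triflate with a methyl Grignard reagent is fast at low temperature and should install C17 with the C7=C8 bond fixed where the triflate was; the free hydroxyl only consumes one equivalent of reagent.

Step 13
Reactants: 19 the axial alcohol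
Product: 20 (2R,5R,9R,10R,13S)-13-(tert-butyldimethylsilyloxy)labda-7,14-dien-2-ol (equatorial 2-hydroxyl)
Conditions: Al(OiPr)3, acetone (cat.), i-PrOH/toluene, reflux
Reagents that add atoms: none
Why: Meerwein–Ponndorf–Verley/Oppenauer hydride exchange equilibrates the carbinol through the C2 ketone, and the equatorial (2R) alcohol should prevail because the axial hydroxyl is syn-axial to both the C10 methyl and the axial C4 methyl.

Step 14
Reactants: 20 the equatorial alcohol; 21 3-methylbut-2-enoyl chloride
Product: 22 (2R,5R,9R,10R,13S)-13-(tert-butyldimethylsilyloxy)labda-7,14-dien-2-yl 3-methylbut-2-enoate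
Conditions: pyridine, CH2Cl2, 0 °C to rt
Reagents that add atoms: none
Why: Acylation of the unhindered equatorial alcohol by the acid chloride (nucleophilic acyl substitution), with pyridine as the only base, avoids deconjugation of the 3-methylbut-2-enoyl group, and C2 keeps its configuration.

Step 15
Reactants: 22 the silyl-protected ester
Product: 23 (2R,5R,9R,10R,13S)-13-hydroxylabda-7,14-dien-2-yl 3-methylbut-2-enoate (target)
Conditions: Bu4NF, THF, 50 °C
Reagents that add atoms: none
Why: Fluoride-induced desilylation of the tertiary silyl ether should leave the hindered conjugated ester and the alkenes untouched and give the target.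

**Compound list**

1 | (S)-(+)-linalool, (3S)-3,7-dimethylocta-1,6-dien-3-ol | C=C[C@@](C)(O)CCC=C(C)C | starting material
2 | tert-butyl{[(3S)-3,7-dimethylocta-1,6-dien-3-yl]oxy}dimethylsilane | C=C[C@@](C)(O[Si](C)(C)C(C)(C)C)CCC=C(C)C | intermediate
3 | (2E,6S)-6-(tert-butyldimethylsilyloxy)-2,6-dimethylocta-2,7-dien-1-ol | C=C[C@@](C)(O[Si](C)(C)C(C)(C)C)CC/C=C(\C)CO | intermediate
4 | [(2S,3S)-3-[(3S)-3-(tert-butyldimethylsilyloxy)-3-methylpent-4-en-1-yl]-2-methyloxiran-2-yl]methanol | C=C[C@@](C)(O[Si](C)(C)C(C)(C)C)CC[C@@H]1O[C@@]1(C)CO | intermediate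
5 | ethynyltrimethylsilane | C#C[Si](C)(C)C | starting material
6 | (2R,3S)-3-[(3S)-3-(tert-butyldimethylsilyloxy)-3-methylpent-4-en-1-yl]-2-methyl-5-(trimethylsilyl)pent-4-yne-1,2-diol | C=C[C@@](C)(O[Si](C)(C)C(C)(C)C)CC[C@@H](C#C[Si](C)(C)C)[C@@](C)(O)CO | intermediate
7 | (2R,3S)-3-[(3S)-3-(tert-butyldimethylsilyloxy)-3-methylpent-4-en-1-yl]-2-methylpent-4-yne-1,2-diol | C=C[C@@](C)(O[Si](C)(C)C(C)(C)C)CC[C@@H](C#C)[C@@](C)(O)CO | intermediate
8 | (E)-alkenyldimethylalane from 7 (CH3 on C10, AlMe2 on C1; the glycol is present as its aluminium alkoxide) | C=C[C@@](C)(O[Si](C)(C)C(C)(C)C)CC[C@@H](/C(C)=C/[Al](C)C)[C@@](C)(O)CO | intermediate (not isolated)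
9 | (2R,3S,4E)-3-[(3S)-3-(tert-butyldimethylsilyloxy)-3-methylpent-4-en-1-yl]-5-iodo-2,4-dimethylpent-4-ene-1,2-diol | C=C[C@@](C)(O[Si](C)(C)C(C)(C)C)CC[C@@H](/C(C)=C/I)[C@@](C)(O)CO | intermediate
10 | 1,1-diethoxy-3-methylbut-2-ene (3-methylbut-2-enal diethyl acetal) | CCOC(OCC)C=C(C)C | starting material
11 | (4R)-4-[(1E,3S,6S)-6-(tert-butyldimethylsilyloxy)-1-iodo-2,6-dimethylocta-1,7-dien-3-yl]-4-methyl-2-(2-methylprop-1-en-1-yl)-1,3-dioxolane (both acetal epimers) | C=C[C@@](C)(O[Si](C)(C)C(C)(C)C)CC[C@@H](/C(C)=C/I)[C@]1(C)COC(C=C(C)C)O1 | intermediate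
12 | tributyl(1-ethoxyethenyl)stannane | CCCC[Sn](CCCC)(CCCC)C(=C)OCC | starting material
13 | (4R)-4-[(3E,5S,8S)-8-(tert-butyldimethylsilyloxy)-2-ethoxy-4,8-dimethyldeca-1,3,9-trien-5-yl]-4-methyl-2-(2-methylprop-1-en-1-yl)-1,3-dioxolane (both acetal epimers) | C=C[C@@](C)(O[Si](C)(C)C(C)(C)C)CC[C@@H](/C(C)=C/C(=C)OCC)[C@]1(C)COC(C=C(C)C)O1 | intermediate
14 | tricyclic acetal: 2-ethoxycyclohex-1-ene ring A fused at C5–C10 to the oxane C5–C6–O–C8–C9–C10, with an O–CH2 bridge from C6 to C8; H-5 trans and C9 side chain cis to the C10 methyl | C=C[C@@](C)(O[Si](C)(C)C(C)(C)C)CC[C@@H]1[C@]2(C)CO[C@@H](O2)[C@@H]3C(C)(C)CC(OCC)=C[C@@]13C | intermediate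
15 | keto aldehyde: ring A cyclohexanone (C2=O) with a formyl group on C5 and, on C10, the methyl group and the CH(side chain)–C(=O)CH3 arm | C=C[C@@](C)(O[Si](C)(C)C(C)(C)C)CC[C@H](C(C)=O)[C@]1(C)CC(=O)CC(C)(C)[C@H]1C=O | intermediate (not isolated)
16 | 13-(tert-butyldimethylsilyloxy)-17-norlabda-6,14-diene-2,8-dione (trans-fused; C9 side chain equatorial; 13S) | C=C[C@@](C)(O[Si](C)(C)C(C)(C)C)CC[C@@H]1C(=O)C=C[C@@H]2C(C)(C)CC(=O)C[C@@]12C | intermediate
17 | dilithium C7=C8 enolate and C2 alkoxide from 16 | C=C[C@@](C)(O[Si](C)(C)C(C)(C)C)CC[C@@H]1C([O-])=CC[C@@H]2C(C)(C)C[C@H]([O-])C[C@@]12C.[Li+].[Li+] | intermediate (not isolated)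
18 | 13-(tert-butyldimethylsilyloxy)-2-hydroxy-17-norlabda-7,14-dien-8-yl trifluoromethanesulfonate (axial 2-hydroxyl) | C=C[C@@](C)(O[Si](C)(C)C(C)(C)C)CC[C@@H]1C(OS(=O)(=O)C(F)(F)F)=CC[C@@H]2C(C)(C)C[C@H](O)C[C@@]12C | intermediate
19 | (2S,5R,9R,10R,13S)-13-(tert-butyldimethylsilyloxy)labda-7,14-dien-2-ol | C=C[C@@](C)(O[Si](C)(C)C(C)(C)C)CC[C@@H]1C(C)=CC[C@@H]2C(C)(C)C[C@H](O)C[C@@]12C | intermediate
20 | (2R,5R,9R,10R,13S)-13-(tert-butyldimethylsilyloxy)labda-7,14-dien-2-ol | C=C[C@@](C)(O[Si](C)(C)C(C)(C)C)CC[C@@H]1C(C)=CC[C@@H]2C(C)(C)C[C@@H](O)C[C@@]12C | intermediate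
21 | 3-methylbut-2-enoyl chloride | CC(C)=CC(=O)Cl | starting material
22 | (2R,5R,9R,10R,13S)-13-(tert-butyldimethylsilyloxy)labda-7,14-dien-2-yl 3-methylbut-2-enoate | C=C[C@@](C)(O[Si](C)(C)C(C)(C)C)CC[C@@H]1C(C)=CC[C@@H]2C(C)(C)C[C@@H](OC(=O)C=C(C)C)C[C@@]12C | intermediate
23 | (2R,5R,9R,10R,13S)-13-hydroxylabda-7,14-dien-2-yl 3-methylbut-2-enoate | C=C[C@@](C)(O)CC[C@@H]1C(C)=CC[C@@H]2C(C)(C)C[C@@H](OC(=O)C=C(C)C)C[C@@]12C | target

**Step count**

Total steps: 15. Longest linear sequence: 15 steps (from 1; compounds 5, 10, 12 and 21 are commercial partners).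

**Steps most likely to fail**

1. Step 9 (Proposed new method). After ionisation the cation may lose a proton to a 1-alkoxydiene or add a second molecule of dienol ether instead of cyclising. Competing chair and boat pathways may also erode facial selectivity at C10. Because C8 is excised and C9 is equilibrated later, the epoxide from D-(−)-diethyl tartrate would serve if the intrinsic facial sense proved opposite. Fallback by known chemistry, without the tether, from 9: the glycol is protected with 2,2-dimethoxypropane and pyridinium p-toluenesulfonate as the iodoalkene acetonide F1. Stille coupling with 12 gives the ethoxydiene acetonide F2. A high-pressure thermal Diels–Alder reaction with 3-methylbut-2-enal (CH2Cl2, about 12 kbar), in which the dienophile should add anti to the dioxolane-bearing C8 at the allylic centre C9, gives the ring A aldehyde F3. H5IO6 and then NaOMe, as in step 10, bring the sequence back to 16.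

2. Step 4. The alane may attack or ionise the fully substituted C8, leading to poor regioselectivity or to rearrangement of the epoxide to a carbonyl compound. Fallback from 4, in which regiochemistry rests on sterics instead of chelation: the primary hydroxyl is silylated (Et3SiCl, imidazole) to the triethylsilyl ether F4. Lithium (trimethylsilyl)acetylide with BF3·OEt2 at −78 °C opens the epoxide by SN2 at the secondary C9 to the alkynyl carbinol F5. K2CO3 in MeOH followed by pyridinium p-toluenesulfonate in MeOH removes the alkynyl and primary silyl groups and returns to 7.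

3. Step 11. The borohydride may reduce the enone carbonyl directly, or the C2 alkoxide may be triflated along with the enolate. Fallback from 16, in which the two carbonyl groups are handled separately: [(Ph3P)CuH]6 with Me3SiCl reduces only the enone and gives the silyl enol ether F6 with the C2 ketone intact. PhNTf2 with CsF converts it into the keto triflate F7. MeZnCl with Pd(PPh3)4 gives the labdadienone F8. Meerwein–Ponndorf–Verley reduction under equilibrating conditions (Al(OiPr)3, i-PrOH, reflux) gives the equatorial alcohol and returns to 20.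

**Further compounds**

F1 | step 9 | (4R)-4-[(1E,3S,6S)-6-(tert-butyldimethylsilyloxy)-1-iodo-2,6-dimethylocta-1,7-dien-3-yl]-2,2,4-trimethyl-1,3-dioxolane | C=C[C@@](C)(O[Si](C)(C)C(C)(C)C)CC[C@@H](/C(C)=C/I)[C@]1(C)COC(C)(C)O1
F2 | step 9 | (4R)-4-[(3E,5S,8S)-8-(tert-butyldimethylsilyloxy)-2-ethoxy-4,8-dimethyldeca-1,3,9-trien-5-yl]-2,2,4-trimethyl-1,3-dioxolane | C=C[C@@](C)(O[Si](C)(C)C(C)(C)C)CC[C@@H](/C(C)=C/C(=C)OCC)[C@]1(C)COC(C)(C)O1
F3 | step 9 | ring A aldehyde: 2-ethoxycyclohex-1-ene with C4 gem-dimethyl, C5 formyl and C10 methyl, C10 bearing C9H(side chain)(2,2,4-trimethyl-1,3-dioxolan-4-yl) | C=C[C@@](C)(O[Si](C)(C)C(C)(C)C)CC[C@H]([C@]1(C)COC(C)(C)O1)[C@]2(C)C=C(OCC)CC(C)(C)[C@H]2C=O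
F4 | step 4 | triethylsilyl ether of epoxy alcohol 4 | C=C[C@@](C)(O[Si](C)(C)C(C)(C)C)CC[C@@H]1O[C@@]1(C)CO[Si](CC)(CC)CC
F5 | step 4 | (2R,3S)-3-[(3S)-3-(tert-butyldimethylsilyloxy)-3-methylpent-4-en-1-yl]-2-methyl-1-(triethylsilyloxy)-5-(trimethylsilyl)pent-4-yn-2-ol | C=C[C@@](C)(O[Si](C)(C)C(C)(C)C)CC[C@@H](C#C[Si](C)(C)C)[C@@](C)(O)CO[Si](CC)(CC)CC
F6 | step 11 | 13-(tert-butyldimethylsilyloxy)-8-(trimethylsilyloxy)-17-norlabda-7,14-dien-2-one | C=C[C@@](C)(O[Si](C)(C)C(C)(C)C)CC[C@@H]1C(O[Si](C)(C)C)=CC[C@@H]2C(C)(C)CC(=O)C[C@@]12C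
F7 | step 11 | 13-(tert-butyldimethylsilyloxy)-2-oxo-17-norlabda-7,14-dien-8-yl trifluoromethanesulfonate | C=C[C@@](C)(O[Si](C)(C)C(C)(C)C)CC[C@@H]1C(OS(=O)(=O)C(F)(F)F)=CC[C@@H]2C(C)(C)CC(=O)C[C@@]12C
F8 | step 11 | 13-(tert-butyldimethylsilyloxy)labda-7,14-dien-2-one | C=C[C@@](C)(O[Si](C)(C)C(C)(C)C)CC[C@@H]1C(C)=CC[C@@H]2C(C)(C)CC(=O)C[C@@]12C
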